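**Retrosynthetic overview**
1. The sulfate is carried as a 2,2,2-trichloroethyl diester. All other phenols are benzyl ethers or a diphenylmethylene ketal, so one reductive step ends the route.
2. The C2–aryl bond and the C2 and C3 stereocentres come from an enantioselective conjugate arylation of an achiral 3-(flavon-8-yl)chromone, so ring B is attached last.
3. Ring C of that chromone comes from one base-induced cascade on an 8-(2-oxoethyl)flavone whose O7″ carries the 2,4-bis(benzyloxy)-6-fluorobenzoyl group. An O-to-C aroyl shift makes C3–C4, and displacement of fluoride by the enolate oxygen makes O1–C8a.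
4. Enabling feature: O7″, the oxygen that must end up sulfated, sits on ring A″ ortho to C8″, so along O7″–C7″–C8″–C3 the ester carbonyl reaches C3 through a five-membered transition state. In ring A, C8a is ortho to C4, so the new ketone activates it, and the shift frees O7″ as the only phenol.
5. Ring order: rings A″, C″ and B″ come with luteolin, the two-carbon arm comes from a Claisen rearrangement and alkene cleavage, ring A comes from 5-fluororesorcinol, then ring C is closed, then ring B is added.

Key step: step 10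

Assumption: the sulfate is delivered in the protonated form drawn, by acidifying its ammonium salt; the (S)-ligand of step 12 is taken to give 2R by analogy with its sense on cyclic enones, and its antipode is used if the sense proves opposite.

Step 1
Reactants: 1 luteolin; 2 dichlorodiphenylmethane
Product: 3 2-(2,2-diphenyl-1,3-benzodioxol-5-yl)-5,7-dihydroxy-4H-chromen-4-one (3′,4′-O-diphenylmethylene-luteolin)
Conditions: Ph2CCl2, Ph2O, 175 °C
Reagents that add atoms: dichlorodiphenylmethane ClC(Cl)(c1ccccc1)c1ccccc1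
Why: The catechol is the only pair of adjacent hydroxyls, so double substitution of the gem-dichloride closes the five-membered ketal there and leaves the 5-OH and 7-OH free (catechol ketalisation).

Step 2
Reactants: 3; 4 allyl bromide
Product: 5 7-allyloxy-2-(2,2-diphenyl-1,3-benzodioxol-5-yl)-5-hydroxy-4H-chromen-4-one
Conditions: allyl bromide (1.05 equiv), K2CO3, DMF, 23 °C
Reagents that add atoms: allyl bromide C=CCBr
Why: The 7-OH is the more acidic, unchelated phenol while the 5-OH is hydrogen-bonded to the C4 carbonyl, so a Williamson etherification with one equivalent should stop at O7.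

Step 3
Reactants: 5; 6 benzyl bromide
Product: 7 7-allyloxy-5-benzyloxy-2-(2,2-diphenyl-1,3-benzodioxol-5-yl)-4H-chromen-4-one
Conditions: BnBr, K2CO3, DMF, 80 °C
Reagents that add atoms: benzyl bromide BrCc1ccccc1
Why: Forcing Williamson conditions overcome the chelation and benzylate the one remaining phenol.

Step 4
Reactants: 7
Product: 8 8-allyl-5-benzyloxy-2-(2,2-diphenyl-1,3-benzodioxol-5-yl)-7-hydroxy-4H-chromen-4-one
Conditions: PhNEt2, 200 °C, sealed tube
Reagents that add atoms: none
Why: The aromatic Claisen rearrangement ([3,3] shift, then tautomerisation) should move the allyl group to C8, favoured over C6 by the higher double-bond character of C7–C8 and by crowding next to the 5-benzyloxy group, and it uncovers the 7-OH as the only free phenol.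

Step 5
Reactants: 9 5-fluororesorcinol; 6 benzyl bromide
Product: 10 1,3-bis(benzyloxy)-5-fluorobenzene
Conditions: BnBr (2.2 equiv), K2CO3, DMF, 60 °C
Reagents that add atoms: benzyl bromide BrCc1ccccc1
Why: A double Williamson etherification of two equivalent phenols has no selectivity issue.

Step 6
Reactants: 10
Product: 11 2,4-bis(benzyloxy)-6-fluorobenzaldehyde
Conditions: POCl3, DMF, 0 → 60 °C; then ice-water
Reagents that add atoms: N,N-dimethylformamide CN(C)C=O; water O
Why: The Vilsmeier–Haack formylation should attack para to one benzyloxy group and ortho to the other, next to the small fluorine, because the site between the two benzyloxy groups is more crowded.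

Step 7
Reactants: 11
Product: 12 2,4-bis(benzyloxy)-6-fluorobenzoic acid
Conditions: NaClO2, NaH2PO4, 2-methyl-2-butene, t-BuOH–THF–H2O, 23 °C
Reagents that add atoms: sodium chlorite [Na+].[O-]Cl=O
Why: The Pinnick oxidation converts the aldehyde into the acid, and the alkene scavenger protects the electron-rich ring from chlorination.

Step 8
Reactants: 12; 8
Product: 14 8-allyl-5-benzyloxy-2-(2,2-diphenyl-1,3-benzodioxol-5-yl)-4-oxo-4H-chromen-7-yl 2,4-bis(benzyloxy)-6-fluorobenzoate, via acid chloride 13 (not isolated)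
Conditions: (COCl)2, DMF (cat.), CH2Cl2, 0 → 23 °C; then 8, Et3N, DMAP (cat.), CH2Cl2, 0 → 23 °C
Reagents that add atoms: none
Why: DMAP-catalysed acylation of the single free phenol by the acid chloride installs the aroyl group on O7″, where it serves both as protecting group and as tethered acyl donor.

Step 9
Reactants: 14
Product: 16 5-benzyloxy-2-(2,2-diphenyl-1,3-benzodioxol-5-yl)-4-oxo-8-(2-oxoethyl)-4H-chromen-7-yl 2,4-bis(benzyloxy)-6-fluorobenzoate, via vicinal diol 15 (not isolated)
Conditions: OsO4 (2 mol %), NaIO4, 2,6-lutidine, dioxane–H2O, 23 °C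
Reagents that add atoms: osmium tetroxide O=[Os](=O)(=O)=O; sodium periodate [Na+].[O-]I(=O)(=O)=O
Why: In the Lemieux–Johnson cleavage the terminal alkene is dihydroxylated much faster than the electron-poor flavone double bond, and periodate cuts the diol to the arylacetaldehyde under nearly neutral conditions that spare the aryl ester.

Step 10
Reactants: 16
Product: 18 5,7-bis(benzyloxy)-3-[5-benzyloxy-2-(2,2-diphenyl-1,3-benzodioxol-5-yl)-7-hydroxy-4-oxo-4H-chromen-8-yl]-4H-chromen-4-one, via 2-aryl-3-oxopropanal 17 (not isolated)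
Conditions: Cs2CO3 (3 equiv), dry DMF (0.02 M), Ar, 23 °C, then 60 °C; pH 6 buffer
Reagents that add atoms: none
Why: Proposed new method: Cs2CO3 enolises the arylacetaldehyde, and the enolate carbon C3 attacks the neighbouring aryl ester carbonyl through a five-membered (5-exo-trig) tetrahedral intermediate that collapses with loss of the O7″ phenoxide, which forms C3–C4 and gives 17 as its enolate. On warming, the formyl-derived enolate oxygen O1 adds to the fluorine-bearing carbon C8a, which is activated by the ortho C4 carbonyl and not deactivated by the two meta benzyloxy groups, and loss of fluoride closes ring C in a 6-endo-trig addition–elimination (formally an oxa-6π closure followed by loss of HF) that makes the pyranone aromatic. The closest known reaction types are the Baker–Venkataraman O-to-C aroyl transfer and the base-induced cyclisation of 1-(2-fluoroaryl)-1,3-dicarbonyl compounds to chromones, and what is new is their union across a one-atom-shorter tether on an arylacetaldehyde. No stereocentre is created, and the C3–C8″ axis, flanked on the chromone side only by H and C=O, should rotate freely enough not to matter. The step needs C- rather than O-acylation, which the tether geometry secures, and closure by O1 rather than by the freed O7″ phenoxide, which the six- versus seven-membered ring size favours. Furan formation by the freed phenol should be held back because excess carbonate in dry DMF keeps both the phenol and the dicarbonyl unit deprotonated.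

Step 11
Reactants: 18; 19 2,2,2-trichloroethyl chlorosulfate
Product: 20 8-[5,7-bis(benzyloxy)-4-oxo-4H-chromen-3-yl]-5-benzyloxy-2-(2,2-diphenyl-1,3-benzodioxol-5-yl)-4-oxo-4H-chromen-7-yl 2,2,2-trichloroethyl sulfate
Conditions: 19, Et3N, DMAP, THF, 0 → 23 °C
Reagents that add atoms: 2,2,2-trichloroethyl chlorosulfate ClS(=O)(=O)OCC(Cl)(Cl)Cl
Why: The only free hydroxyl is O7″, so sulfonyl transfer from the chlorosulfate fixes the sulfate site as a neutral diester while the molecule still has no stereocentre that base could harm.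

Step 12
Reactants: 20; 21 4-(benzyloxy)phenylboronic acid
Product: 22 8-{(2R,3S)-5,7-bis(benzyloxy)-2-[4-(benzyloxy)phenyl]-4-oxochroman-3-yl}-5-benzyloxy-2-(2,2-diphenyl-1,3-benzodioxol-5-yl)-4-oxo-4H-chromen-7-yl 2,2,2-trichloroethyl sulfate
Conditions: 21 (3 equiv), Pd(OCOCF3)2 (10 mol %), (S)-t-BuPyOx (12 mol %), NH4PF6 (30 mol %), H2O (5 equiv), ClCH2CH2Cl, 60 °C
Reagents that add atoms: 4-(benzyloxy)phenylboronic acid OB(O)c1ccc(OCc2ccccc2)cc1
Why: Proposed new method: a cationic aryl complex of divalent palladium bearing the chiral pyridine–oxazoline ligand should insert the C2=C3 bond with the aryl group going to the unsubstituted C2 and the metal to C3, the tert-butyl group of the ligand choosing the face so that C2 becomes R; protonolysis of the palladium enolate by water and enolisation in the weakly acidic medium let C3 settle as S with the two aryl groups trans; the flavone unit should stay untouched because its β-carbon is fully substituted; the closest known reaction type is the enantioselective conjugate addition of arylboronic acids to 3-unsubstituted chromones, which gives flavanones without base and so without racemisation by ring opening.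

Step 13
Reactants: 22
Product: 24 (2R,3S)-morelloflavone 7″-O-sulfate, the target, via ammonium sulfate salt 23 (not isolated)
Conditions: H2 (1 atm), Pd/C (10 %), HCO2NH4, THF–MeOH, 23 °C; then cold 0.1 M HCl, C18 cartridge
Reagents that add atoms: none
Why: Palladium-catalysed hydrogenolysis cleaves the four benzyl ethers and the diphenylmethylene ketal while formate-driven reductive fragmentation of the trichloroethyl ester releases the aryl sulfate as its ammonium salt in a near-neutral buffer that should spare the sulfate, the flavone double bond and the C2 and C3 stereocentres, and brief cold acidification gives the acid form.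

**Compound list**
1 | luteolin | O=c1cc(-c2ccc(O)c(O)c2)oc2cc(O)cc(O)c12 | starting material
2 | dichlorodiphenylmethane | ClC(Cl)(c1ccccc1)c1ccccc1 | starting material
3 | 3′,4′-O-diphenylmethylene-luteolin | O=c1cc(-c2ccc3OC(c4ccccc4)(c4ccccc4)Oc3c2)oc2cc(O)cc(O)c12 | intermediate
4 | allyl bromide | C=CCBr | starting material
5 | 7-O-allyl ether of 3 | O=c1cc(-c2ccc3OC(c4ccccc4)(c4ccccc4)Oc3c2)oc2cc(OCC=C)cc(O)c12 | intermediate
6 | benzyl bromide | BrCc1ccccc1 | starting material
7 | 7-O-allyl-5-O-benzyl ether of 3 | O=c1cc(-c2ccc3OC(c4ccccc4)(c4ccccc4)Oc3c2)oc2cc(OCC=C)cc(OCc3ccccc3)c12 | intermediate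
8 | 8-allyl-5-benzyloxy-7-hydroxyflavone ketal | O=c1cc(-c2ccc3OC(c4ccccc4)(c4ccccc4)Oc3c2)oc2c(CC=C)c(O)cc(OCc3ccccc3)c12 | intermediate
9 | 5-fluororesorcinol | Oc1cc(O)cc(F)c1 | starting material
10 | 1,3-bis(benzyloxy)-5-fluorobenzene | Fc1cc(OCc2ccccc2)cc(OCc2ccccc2)c1 | intermediate
11 | 2,4-bis(benzyloxy)-6-fluorobenzaldehyde | O=Cc1c(F)cc(OCc2ccccc2)cc1OCc1ccccc1 | intermediate
12 | 2,4-bis(benzyloxy)-6-fluorobenzoic acid | OC(=O)c1c(F)cc(OCc2ccccc2)cc1OCc1ccccc1 | intermediate
13 | 2,4-bis(benzyloxy)-6-fluorobenzoyl chloride | ClC(=O)c1c(F)cc(OCc2ccccc2)cc1OCc1ccccc1 | intermediate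
14 | 7-O-aroyl-8-allylflavone | O=c1cc(-c2ccc3OC(c4ccccc4)(c4ccccc4)Oc3c2)oc2c(CC=C)c(OC(=O)c3c(F)cc(OCc4ccccc4)cc3OCc3ccccc3)cc(OCc3ccccc3)c12 | intermediate
15 | 7-O-aroyl-8-(2,3-dihydroxypropyl)flavone (racemic) | O=c1cc(-c2ccc3OC(c4ccccc4)(c4ccccc4)Oc3c2)oc2c(CC(O)CO)c(OC(=O)c3c(F)cc(OCc4ccccc4)cc3OCc3ccccc3)cc(OCc3ccccc3)c12 | intermediate
16 | 7-O-aroyl-8-(2-oxoethyl)flavone | O=c1cc(-c2ccc3OC(c4ccccc4)(c4ccccc4)Oc3c2)oc2c(CC=O)c(OC(=O)c3c(F)cc(OCc4ccccc4)cc3OCc3ccccc3)cc(OCc3ccccc3)c12 | intermediate
17 | 3-[2,4-bis(benzyloxy)-6-fluorophenyl]-2-(7-hydroxyflavon-8-yl)-3-oxopropanal (enolised) | O=c1cc(-c2ccc3OC(c4ccccc4)(c4ccccc4)Oc3c2)oc2c(C(C=O)C(=O)c3c(F)cc(OCc4ccccc4)cc3OCc3ccccc3)c(O)cc(OCc3ccccc3)c12 | intermediate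
18 | 3-(7-hydroxyflavon-8-yl)-5,7-bis(benzyloxy)chromone | O=c1c2c(OCc3ccccc3)cc(OCc3ccccc3)cc2occ1-c1c(O)cc(OCc2ccccc2)c2c(=O)cc(-c3ccc4OC(c5ccccc5)(c5ccccc5)Oc4c3)oc12 | intermediate
19 | 2,2,2-trichloroethyl chlorosulfate | ClS(=O)(=O)OCC(Cl)(Cl)Cl | starting material
20 | 7″-O-(2,2,2-trichloroethoxysulfonyl) derivative of 18 | O=c1c2c(OCc3ccccc3)cc(OCc3ccccc3)cc2occ1-c1c(OS(=O)(=O)OCC(Cl)(Cl)Cl)cc(OCc2ccccc2)c2c(=O)cc(-c3ccc4OC(c5ccccc5)(c5ccccc5)Oc4c3)oc12 | intermediate
21 | 4-(benzyloxy)phenylboronic acid | OB(O)c1ccc(OCc2ccccc2)cc1 | starting material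
22 | fully protected (2R,3S)-flavanone–flavone trichloroethyl sulfate | O=C1c2c(OCc3ccccc3)cc(OCc3ccccc3)cc2O[C@@H](c2ccc(OCc3ccccc3)cc2)[C@@H]1c1c(OS(=O)(=O)OCC(Cl)(Cl)Cl)cc(OCc2ccccc2)c2c(=O)cc(-c3ccc4OC(c5ccccc5)(c5ccccc5)Oc4c3)oc12 | intermediate
23 | ammonium salt of the target | O=C1c2c(O)cc(O)cc2O[C@@H](c2ccc(O)cc2)[C@@H]1c1c(OS(=O)(=O)[O-])cc(O)c2c(=O)cc(-c3ccc(O)c(O)c3)oc12.[NH4+] | intermediate
24 | (2R,3S)-morelloflavone 7″-O-sulfate | O=C1c2c(O)cc(O)cc2O[C@@H](c2ccc(O)cc2)[C@@H]1c1c(OS(=O)(=O)O)cc(O)c2c(=O)cc(-c3ccc(O)c(O)c3)oc12 | target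

**Total steps:** 13. **Longest linear sequence:** 10 (steps 1–4 and 8–13).

**Steps most likely to fail**

Step 10. Several processes may outrun the displacement of fluoride. The freed phenol may cyclodehydrate onto one of the two carbonyl groups, the aldehyde may undergo intermolecular aldol reaction, or the aryl ester may be hydrolysed. In the fallback the C3–C8″ bond is made by Suzuki–Miyaura coupling of two finished benzopyranones, the standard isoflavone construction. It sets out from 3. MOMCl and i-Pr2NEt give the 7-O-methoxymethyl ether F1, and BnBr with K2CO3 at 80 °C gives the 5-O-benzyl ether F2. I2 with AgOCOCF3 then gives the 8-iodide F3, and B2pin2, PdCl2(dppf) and KOAc give the 8-pinacolboronate F4. Separately, commercial 2′-hydroxy-4′,6′-bis(benzyloxy)acetophenone is condensed with DMF dimethyl acetal to the enaminone F5, which I2 cyclises to 3-iodo-5,7-bis(benzyloxy)chromone F6. Coupling of F4 with F6 (Pd(OAc)2, SPhos, K3PO4, toluene–H2O) gives the 7″-O-methoxymethyl chromone–flavone F7. HCl in MeOH–THF removes the acetal and comes back to the route at 18.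

Step 12. Migratory insertion may be slow next to the bulky aryl group on C3, and the boronic acid may protodeboronate. Traces of zerovalent palladium may cause reductive loss of the trichloroethyl group, and facial selectivity may be poor. The fallback is a copper-mediated racemic arylation followed by resolution with recycling, and it sets out from 18. Excess (4-benzyloxyphenyl)magnesium bromide with CuBr·SMe2 and Me3SiCl in THF at −40 °C, then acidic work-up, gives the racemic trans-flavanone F8. Preparative chromatography on a chiral phase gives the (2R,3S)-flavanone F9. The unwanted antipode is racemised with a trace of DBU (ring opening and reclosure) and fed back. Sulfation of F9 with 19 (Et3N, DMAP, THF, 0 °C) comes back to the route at 22.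

Step 13. The flavone double bond or the benzylic C2–O1 bond may be over-reduced. The sulfate may hydrolyse if the medium turns acidic, and racemisation may set in once the 4′-OH is free if the medium turns basic. The fallback splits the reductive work into two different reactions and sets out from 22. Zn and HCO2NH4 in MeOH–THF fragment only the trichloroethyl ester and give the ammonium salt of the still benzylated sulfate F10. Hydrogenolysis of this stable salt (H2, Pd(OH)2/C, THF–MeOH with NH4OAc buffer) can then be followed and stopped on its own, and it comes back to the route at 23.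

**Further compounds**
F1 | step 10 | 7-O-methoxymethyl ether of 3 | O=c1cc(-c2ccc3OC(c4ccccc4)(c4ccccc4)Oc3c2)oc2cc(OCOC)cc(O)c12
F2 | step 10 | 5-O-benzyl-7-O-methoxymethyl ether of 3 | O=c1cc(-c2ccc3OC(c4ccccc4)(c4ccccc4)Oc3c2)oc2cc(OCOC)cc(OCc3ccccc3)c12
F3 | step 10 | 8-iodide of F2 | O=c1cc(-c2ccc3OC(c4ccccc4)(c4ccccc4)Oc3c2)oc2c(I)c(OCOC)cc(OCc3ccccc3)c12
F4 | step 10 | 8-pinacolboronate of F2 | O=c1cc(-c2ccc3OC(c4ccccc4)(c4ccccc4)Oc3c2)oc2c(B3OC(C)(C)C(C)(C)O3)c(OCOC)cc(OCc3ccccc3)c12
F5 | step 10 | (E)-1-[2,4-bis(benzyloxy)-6-hydroxyphenyl]-3-(dimethylamino)prop-2-en-1-one | CN(C)/C=C/C(=O)c1c(O)cc(OCc2ccccc2)cc1OCc1ccccc1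
F6 | step 10 | 3-iodo-5,7-bis(benzyloxy)-4H-chromen-4-one | O=c1c(I)coc2cc(OCc3ccccc3)cc(OCc3ccccc3)c12
F7 | step 10 | 7″-O-methoxymethyl ether of 18 | O=c1c2c(OCc3ccccc3)cc(OCc3ccccc3)cc2occ1-c1c(OCOC)cc(OCc2ccccc2)c2c(=O)cc(-c3ccc4OC(c5ccccc5)(c5ccccc5)Oc4c3)oc12
F8 | step 12 | (±)-trans-flavanone–flavone with free 7″-OH (racemate, drawn flat) | O=C1c2c(OCc3ccccc3)cc(OCc3ccccc3)cc2OC(c2ccc(OCc3ccccc3)cc2)C1c1c(O)cc(OCc2ccccc2)c2c(=O)cc(-c3ccc4OC(c5ccccc5)(c5ccccc5)Oc4c3)oc12
F9 | step 12 | (2R,3S)-flavanone–flavone with free 7″-OH | O=C1c2c(OCc3ccccc3)cc(OCc3ccccc3)cc2O[C@@H](c2ccc(OCc3ccccc3)cc2)[C@@H]1c1c(O)cc(OCc2ccccc2)c2c(=O)cc(-c3ccc4OC(c5ccccc5)(c5ccccc5)Oc4c3)oc12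
F10 | step 13 | ammonium salt of the benzyl- and ketal-protected (2R,3S)-7″-sulfate | O=C1c2c(OCc3ccccc3)cc(OCc3ccccc3)cc2O[C@@H](c2ccc(OCc3ccccc3)cc2)[C@@H]1c1c(OS(=O)(=O)[O-])cc(OCc2ccccc2)c2c(=O)cc(-c3ccc4OC(c5ccccc5)(c5ccccc5)Oc4c3)oc12.[NH4+]
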